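**Plan**
1. Numbering: C1 (quaternary, CH3), C2, C3, C4 (OH, isopropyl), C5 (ring-fusion CH), C6 (aroyloxy), C7, C8 (CH3)=C9, C10 (isovaleryloxy). The cyclopentane is C1–C5 and the cycloheptene is C1, C5–C10.
2. Retrosynthesis: the two ester C–O bonds and the C8=C9 unsaturation are taken back to a 6,10-dione. Then C1–C5 and C8–C9 are cut in one operation, which opens both rings to a single chain.
3. What allows this cut: in the seven-membered ring, C9–C10–C1 has its oxygen on the middle carbon (a latent oxyallyl cation). C5–C6–C7–C8 has oxygen on its second carbon and methyl on its end (a 2-silyloxydiene). C2–C3–C4 of the five-membered ring is a ready three-atom tether from C1 to C5.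
4. The chain is cut further at C6–C7 (aldehyde + propenyl metal) and C1–C10 (methyl ketone + two-carbon carbenoid), which leaves ring-opened (R)-terpinen-4-ol. Forward: chain assembly in steps 1–7, both rings at once in step 8, adjustment and acylation in steps 9–19.
5. Stereochemistry: C4 comes with terpinen-4-ol and induces C1 in the cycloaddition. C5 is reset by kinetic protonation of the C5=C6 enolate. C6 and C10 come from hydride delivery to the face opposite the C1 methyl group.

Key step: step 8

Assumption: (R)-(−)-terpinen-4-ol is taken as commercially available in enantiopure form.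
Conventions: "top" is the face of the bicycle that carries the C4 oxygen and "bottom" is the face that carries isopropyl. Centres that are planarised later (C6 in 7 and 10, C1 in 10–14) are carried as epimer mixtures and drawn without configuration.

**Step 1**
Reactants: 1 (R)-terpinen-4-ol
Product: 2 (R)-terpinen-4-yl triethylsilyl ether
Conditions: Et3SiOTf, 2,6-lutidine, CH2Cl2, 0 °C
Reagents that add atoms: triethylsilyl triflate, CC[Si](CC)(CC)OS(=O)(=O)C(F)(F)F
Why: Silyl triflate with a hindered pyridine is the standard silylation of a tertiary alcohol; it caps the C4 oxygen, which would otherwise trap the cation of step 8 as a tetrahydrofuran, and leaves C4 untouched.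

**Step 2**
Reactants: 2 (R)-terpinen-4-yl triethylsilyl ether
Product: 4 (R)-3-isopropyl-6-oxo-3-(triethylsilyloxy)heptanal, via secondary ozonide 3 (not isolated)
Conditions: O3, CH2Cl2, −78 °C; PPh3, −78 °C to 25 °C
Reagents that add atoms: ozone, [O-][O+]=O
Why: Ozonolysis with reductive work-up cleaves the only alkene, so the former ring carbons become C1 (methyl ketone) and C6 (aldehyde), with the intact C4 centre between the C2–C3 arm and the C5 arm.

**Step 3**
Reactants: 4 keto aldehyde; 5 (E)-1-bromoprop-1-ene
Product: 7 (5R,8E)-7-hydroxy-5-isopropyl-5-(triethylsilyloxy)dec-8-en-2-one (both C6 epimers), via (E)-prop-1-enylchromium dichloride 6 (not isolated)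
Conditions: CrCl2 (excess), NiCl2 (cat.), DMF, 25 °C; aqueous work-up
Reagents that add atoms: (E)-1-bromoprop-1-ene 5, C/C=C/Br
Why: In the Nozaki–Hiyama–Kishi coupling the alkenylchromium reagent adds to aldehydes but not to ketones and keeps the E geometry; the new C6 carbinol centre is erased in step 5.

**Step 4**
Reactants: 7 hydroxy ketone; 8 1,1-dichloroethane
Product: 10 (E)-2,2-dichloro-6-isopropyl-3-methyl-6-(triethylsilyloxy)undec-9-ene-3,8-diol (C4 as in 1), via 1,1-dichloroethyllithium 9 (not isolated)
Conditions: 8, n-BuLi, THF–Et2O–pentane, −110 °C; then 7, −110 to −90 °C; AcOH, −90 °C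
Reagents that add atoms: 1,1-dichloroethane 8, CC(Cl)Cl
Why: Addition of a lithium carbenoid to the ketone followed by a cold quench forms C1–C10 and delivers a β,β-dichloro carbinol, a non-enolisable mask of the chloro ketone, whose C1 configuration is irrelevant because C1 is planarised in step 8.

**Step 5**
Reactants: 10 dichloro diol
Product: 11 (E)-10,10-dichloro-9-hydroxy-6-isopropyl-9-methyl-6-(triethylsilyloxy)undec-2-en-4-one
Conditions: MnO2, CH2Cl2, 25 °C
Reagents that add atoms: none
Why: Allylic oxidation with MnO2 converts only the secondary allylic alcohol into the (E)-enone, since the tertiary carbinol cannot be oxidised and the neutral medium spares both the silyl ether and the β-silyloxy ketone.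

**Step 6**
Reactants: 11 enone
Product: 12 (Z,E)-2-silyloxydiene C5=C6(OTBS)–C7=C8 that still carries the C1 dichloro carbinol
Conditions: t-BuMe2SiOTf, Et3N, CH2Cl2, −78 to 0 °C
Reagents that add atoms: tert-butyldimethylsilyl triflate, CC(C)(C)[Si](C)(C)OS(=O)(=O)C(F)(F)F
Why: Soft enolisation (silyl triflate and amine) acts on the only enolisable carbonyl, removes the α′ proton at C5 to give the cross-conjugated dienol ether, and gives the Z enol ether because the quaternary C4 avoids the propenyl group.

**Step 7**
Reactants: 12 silyloxydiene carbinol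
Product: 14 acyclic tertiary α-chloro methyl ketone carrying the tethered (Z,E)-2-silyloxydiene (both C1 epimers), via chloro epoxide 13 (not isolated)
Conditions: KN(SiMe3)2 (1 equiv), THF, −78 to 0 °C
Reagents that add atoms: none
Why: The alkoxide displaces one chloride and the resulting α-chloro epoxide opens with a 1,2-chloride shift to the tertiary carbon (the known conversion of carbenoid adducts into α-chloro ketones), so the chloro ketone appears without any acid or electrophilic chlorine touching the diene.

**Step 8**
Reactants: 14 chloro ketone with tethered silyloxydiene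
Product: 16 cis-fused hydroazulen-10-one with C6=C7 OTBS enol ether (OTES and C8–CH3 on top; isopropyl and C1–CH3 and C5–H on the bottom), via oxyallyl cation 15 (not isolated)
Conditions: Et3N, CF3CH2OH, 0.01 M, 0 to 25 °C
Reagents that add atoms: none
Why: Et3N enolises the methyl ketone toward C9 and the strongly ionising, weakly nucleophilic solvent lets chloride leave from tertiary C1, giving oxyallyl cation 15, whose more substituted terminus C1 is attacked by C5, the nucleophilic carbon of the silyl enol ether, while C9 bonds to C8 in the same or an immediately following event. The closest known reaction type is the intramolecular (4+3) cycloaddition of oxyallyl cations made from α-chloro ketones with amine base in trifluoroethanol, which is established for three-atom tethers and for fully substituted, tether-bearing cation termini. The cyclopentane closes 5-exo at C1 through C2–C3–C4, and the cycloheptene closes by union of the two remote termini, 7-endo with respect to the silyloxyallyl unit C6–C7–C8, so C10 emerges as the ketone and C6 as the silyl enol ether. C1 is controlled by C4: the tether methylene C3 must lie on the attacked diene face, allylic 1,3-strain with the Z-OTBS group leaves room only for the small oxygen substituent beside O6 and turns isopropyl to the far side, and the compact arrangement (oxido carbon over the diene, C1 methyl over the open mouth next to C5–H) then places C10 syn to OTES and the methyl syn to isopropyl, as in the target. C5 (cis fusion) and C8 follow from suprafacial bonding to the (Z,E)-diene and are both reset later (steps 11 and 16). The step needs carbon over oxygen closure, cycloaddition over solvent capture, and one diene face; these are served by high dilution, the polarity match of C5 with C1, the short tether and the fixed Z geometry of the enol ether.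

**Step 9**
Reactants: 16 cycloadduct
Product: 17 cis-fused 4-hydroxy-6,10-dione (C5–H on the bottom)
Conditions: HF·pyridine, pyridine, THF, 0 to 25 °C
Reagents that add atoms: none
Why: Fluoride-assisted desilylation removes both silyl groups with protonation of the enol ether at C7, and the non-basic medium avoids retro-aldol cleavage and β-elimination of the new β-hydroxy ketone.

**Step 10**
Reactants: 17 cis-fused hydroxy dione
Product: 18 tris(trimethylsilyl) derivative with C5=C6 and C9=C10 enol ethers plus C4–OSiMe3
Conditions: Me3SiOTf, Et3N, CH2Cl2, 0 to 25 °C, until equilibrated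
Reagents that add atoms: trimethylsilyl triflate, C[Si](C)(C)OS(=O)(=O)C(F)(F)F
Why: Enol silylation with silyl triflate and amine equilibrates through the ammonium triflate toward the more substituted enol ether, so C6 enolises to C5 (which relieves three contiguous cis substituents), C10 can enolise only to C9, and the C5 centre is erased.

**Step 11**
Reactants: 18 tris(trimethylsilyl) derivative
Product: 19 trans-fused 4-hydroxy-6,10-dione (C5–H on top and C1–CH3 on the bottom)
Conditions: Bu4NF, AcOH, THF, −78 to 0 °C
Reagents that add atoms: none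
Why: This is a kinetic protonation of a regiodefined enolate released by fluoride in the presence of acetic acid; the bottom face of C5 is flanked by isopropyl and the C1 methyl, so the proton should arrive from the top to give C5–H syn to the C4 oxygen, and the buffered cold medium prevents return to the cis ketone.

**Step 12**
Reactants: 19 trans-fused hydroxy dione
Product: 20 4,6-dihydroxy-10-ketone (C6–OH on the bottom; 1,3-anti to C4–OH)
Conditions: Me4NBH(OAc)3, MeCN–AcOH, −30 °C
Reagents that add atoms: none
Why: In the Evans–Saksena reduction, boron bound to C4–OH hands its hydride to the top face of the C6 carbonyl, which is also the sterically open face opposite the C1 methyl and isopropyl, giving (6R); the neopentyl C10 ketone lies one atom further from the hydroxyl and is not reduced by this mild reagent.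

**Step 13**
Reactants: 21 4-hydroxybenzoic acid
Product: 23 4-(tert-butyldimethylsilyloxy)benzoic acid, via bis-silylated acid 22 (not isolated)
Conditions: t-BuMe2SiCl, imidazole, DMF, 25 °C; then AcOH–THF–H2O, 25 °C
Reagents that add atoms: tert-butyldimethylsilyl chloride, CC(C)(C)[Si](C)(C)Cl
Why: Exhaustive silylation followed by selective hydrolysis of the labile silyl ester is the usual way to an O-silylated hydroxy acid.

**Step 14**
Reactants: 20 diol ketone; 23 silylated hydroxybenzoic acid
Product: 25 C6 4-(tert-butyldimethylsilyloxy)benzoate of 20, via mixed anhydride 24 (not isolated)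
Conditions: 23, 2,4,6-Cl3C6H2COCl, Et3N, THF, 25 °C; then 20, DMAP, toluene, 40 °C
Reagents that add atoms: 4-(tert-butyldimethylsilyloxy)benzoic acid 23, OC(=O)c1ccc(O[Si](C)(C)C(C)(C)C)cc1
Why: Yamaguchi esterification acylates the hindered secondary C6–OH while the tertiary C4–OH stays inert, and no stereocentre is touched.

**Step 15**
Reactants: 25 keto ester
Product: 26 C9=C10 trimethylsilyl enol ether with C4–OSiMe3
Conditions: Me3SiOTf, Et3N, CH2Cl2, 0 to 25 °C
Reagents that add atoms: trimethylsilyl triflate, C[Si](C)(C)OS(=O)(=O)C(F)(F)F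
Why: Soft enolisation is regiochemically unambiguous because C1 is quaternary, it tolerates the ester and the aryl silyl ether, and it caps C4–OH in passing.

**Step 16**
Reactants: 26 silyl enol ether
Product: 28 C8=C9 en-10-one with free C4–OH, via C4 trimethylsilyl ether 27 (not isolated)
Conditions: Pd(OAc)2, MeCN, 25 °C; then 10% aqueous citric acid–THF
Reagents that add atoms: none
Why: In the Saegusa–Ito oxidation the palladium enolate at C9 loses the C8 hydrogen by β-hydride elimination; this installs C8=C9, erases C8, and is placed here so that no second enol ether competes, after which mild acid frees C4–OH.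

**Step 17**
Reactants: 28 enone
Product: 29 allylic alcohol (C10–OH on the bottom; 10S)
Conditions: NaBH4, CeCl3·7H2O, MeOH, −78 °C
Reagents that add atoms: none
Why: The Luche reduction is 1,2-selective, and hydride should attack the top face, opposite the adjacent C1 methyl and the C6 ester, which places the C10 oxygen syn to the methyl group.

**Step 18**
Reactants: 29 allylic alcohol; 30 isovaleryl chloride
Product: 31 C10 isovalerate with the phenol still silylated
Conditions: pyridine, DMAP (cat.), CH2Cl2, 0 to 25 °C
Reagents that add atoms: isovaleryl chloride 30, CC(C)CC(=O)Cl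
Why: DMAP-catalysed acylation takes the only secondary alcohol and leaves the hindered tertiary C4–OH free.

**Step 19**
Reactants: 31 silylated diester
Product: 32 target (1S,4S,5S,6R,10S in the numbering used here)
Conditions: Bu4NF, AcOH, THF, 0 °C
Reagents that add atoms: none
Why: Buffered fluoride cleaves the aryl silyl ether rapidly and leaves both esters, the allylic system and the tertiary alcohol untouched.

**Compound list**
1 | (R)-terpinen-4-ol | CC1=CC[C@@](O)(C(C)C)CC1 | starting material
2 | (R)-terpinen-4-yl triethylsilyl ether | CC1=CC[C@@](O[Si](CC)(CC)CC)(C(C)C)CC1 | intermediate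
3 | secondary ozonide of 2 | CC12CC[C@](O[Si](CC)(CC)CC)(C(C)C)CC(OO1)O2 | intermediate
4 | (R)-3-isopropyl-6-oxo-3-(triethylsilyloxy)heptanal | O=CC[C@@](O[Si](CC)(CC)CC)(C(C)C)CCC(C)=O | intermediate
5 | (E)-1-bromoprop-1-ene | C/C=C/Br | starting material
6 | (E)-prop-1-enylchromium dichloride | C/C=C/[Cr](Cl)Cl | intermediate
7 | (5R,8E)-7-hydroxy-5-isopropyl-5-(triethylsilyloxy)dec-8-en-2-one | C/C=C/C(O)C[C@@](O[Si](CC)(CC)CC)(C(C)C)CCC(C)=O | intermediate
8 | 1,1-dichloroethane | CC(Cl)Cl | starting material
9 | 1,1-dichloroethyllithium | [Li]C(C)(Cl)Cl | intermediate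
10 | dichloro diol (C6 carbinol, C1 carbinol bearing CCl2CH3) | C/C=C/C(O)C[C@@](O[Si](CC)(CC)CC)(C(C)C)CCC(C)(O)C(C)(Cl)Cl | intermediate
11 | (E)-enone with C1 dichloro carbinol | C/C=C/C(=O)C[C@@](O[Si](CC)(CC)CC)(C(C)C)CCC(C)(O)C(C)(Cl)Cl | intermediate
12 | (Z,E)-2-silyloxydiene with C1 dichloro carbinol | C/C=C/C(O[Si](C)(C)C(C)(C)C)=C/[C@@](O[Si](CC)(CC)CC)(C(C)C)CCC(C)(O)C(C)(Cl)Cl | intermediate
13 | α-chloro epoxide | C/C=C/C(O[Si](C)(C)C(C)(C)C)=C/[C@@](O[Si](CC)(CC)CC)(C(C)C)CCC1(C)OC1(C)Cl | intermediate
14 | acyclic tertiary α-chloro ketone with tethered 2-silyloxydiene | C/C=C/C(O[Si](C)(C)C(C)(C)C)=C/[C@@](O[Si](CC)(CC)CC)(C(C)C)CCC(C)(Cl)C(C)=O | intermediate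
15 | oxyallyl cation (zwitterion) | C/C=C/C(O[Si](C)(C)C(C)(C)C)=C/[C@@](O[Si](CC)(CC)CC)(C(C)C)CC[C+](C)C([O-])=C | intermediate
16 | cis-fused hydroazulen-10-one, C6 OTBS enol ether, C4 OTES | C[C@H]1CC(=O)[C@@]2(C)CC[C@](O[Si](CC)(CC)CC)(C(C)C)[C@H]2C(O[Si](C)(C)C(C)(C)C)=C1 | intermediate
17 | cis-fused 4-hydroxy-6,10-dione | C[C@H]1CC(=O)[C@@]2(C)CC[C@](O)(C(C)C)[C@H]2C(=O)C1 | intermediate
18 | tris(trimethylsilyl) bis-enol ether | C[C@H]1C=C(O[Si](C)(C)C)[C@@]2(C)CC[C@](O[Si](C)(C)C)(C(C)C)C2=C(O[Si](C)(C)C)C1 | intermediate
19 | trans-fused 4-hydroxy-6,10-dione | C[C@H]1CC(=O)[C@@]2(C)CC[C@](O)(C(C)C)[C@@H]2C(=O)C1 | intermediate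
20 | trans-fused 4,6-dihydroxy-10-ketone | C[C@H]1CC(=O)[C@@]2(C)CC[C@](O)(C(C)C)[C@@H]2[C@H](O)C1 | intermediate
21 | 4-hydroxybenzoic acid | OC(=O)c1ccc(O)cc1 | starting material
22 | tert-butyldimethylsilyl 4-(tert-butyldimethylsilyloxy)benzoate | CC(C)(C)[Si](C)(C)OC(=O)c1ccc(O[Si](C)(C)C(C)(C)C)cc1 | intermediate
23 | 4-(tert-butyldimethylsilyloxy)benzoic acid | OC(=O)c1ccc(O[Si](C)(C)C(C)(C)C)cc1 | intermediate
24 | mixed anhydride of 23 and 2,4,6-trichlorobenzoic acid | O=C(OC(=O)c1c(Cl)cc(Cl)cc1Cl)c1ccc(O[Si](C)(C)C(C)(C)C)cc1 | intermediate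
25 | C6 aroyl ester, C10 ketone | C[C@H]1CC(=O)[C@@]2(C)CC[C@](O)(C(C)C)[C@@H]2[C@H](OC(=O)c2ccc(O[Si](C)(C)C(C)(C)C)cc2)C1 | intermediate
26 | C9=C10 trimethylsilyl enol ether, C4 OSiMe3 | C[C@H]1C=C(O[Si](C)(C)C)[C@@]2(C)CC[C@](O[Si](C)(C)C)(C(C)C)[C@@H]2[C@H](OC(=O)c2ccc(O[Si](C)(C)C(C)(C)C)cc2)C1 | intermediate
27 | C8=C9 en-10-one, C4 OSiMe3 | CC1=CC(=O)[C@@]2(C)CC[C@](O[Si](C)(C)C)(C(C)C)[C@@H]2[C@H](OC(=O)c2ccc(O[Si](C)(C)C(C)(C)C)cc2)C1 | intermediate
28 | C8=C9 en-10-one, free C4–OH | CC1=CC(=O)[C@@]2(C)CC[C@](O)(C(C)C)[C@@H]2[C@H](OC(=O)c2ccc(O[Si](C)(C)C(C)(C)C)cc2)C1 | intermediate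
29 | (10S)-allylic alcohol | CC1=C[C@H](O)[C@@]2(C)CC[C@](O)(C(C)C)[C@@H]2[C@H](OC(=O)c2ccc(O[Si](C)(C)C(C)(C)C)cc2)C1 | intermediate
30 | isovaleryl chloride | CC(C)CC(=O)Cl | starting material
31 | C10 isovalerate, phenol silylated | CC1=C[C@H](OC(=O)CC(C)C)[C@@]2(C)CC[C@](O)(C(C)C)[C@@H]2[C@H](OC(=O)c2ccc(O[Si](C)(C)C(C)(C)C)cc2)C1 | intermediate
32 | CNP0086724.2 | CC1=C[C@H](OC(=O)CC(C)C)[C@@]2(C)CC[C@](O)(C(C)C)[C@@H]2[C@H](OC(=O)c2ccc(O)cc2)C1 | target

**Step count**
Total step count: 19. Longest linear sequence: 18 (steps 1–12 and 14–19).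

**Steps most likely to fail**

1. Step 8.
   - What may go wrong: the cation may be intercepted before the second bond forms, either by solvent capture at C1 or by closure of the enolate oxygen onto C6. Bonding may also occur on the other diene face, with isopropyl instead of oxygen beside OTBS, which would put C10 anti to the C4 oxygen.
   - Fallback, from 11 back to 17: the diene is made rigid by a silicon bridge. HF·pyridine removes the triethylsilyl group of 11 to give the β-hydroxy enone F1. t-Bu2Si(OTf)2 and Et3N tie the C4 oxygen and the C6 enol oxygen into the cyclic silyl dienol ether F2. This ring can only hold the Z enol ether and keeps the C4 oxygen beside O6, so isopropyl and the tether are forced onto opposite diene faces.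
   - KN(SiMe3)2 then unmasks the chloro ketone F3. Et3N in CF3CH2OH closes both rings to the silylene-bridged adduct F4, and HF·pyridine releases 17.

2. Step 10.
   - What may go wrong: enolisation may persist toward the less hindered C7, so that C5 is not erased.
   - Fallback, from 17 back to 19: the direction of enolisation is dictated by a tether from the neighbouring oxygen. t-Bu2Si(OTf)2 and Et3N convert 17 into the dioxasiline enol ether F5, in which only the C5=C6 enol places its double bond inside the six-membered O–Si–O ring. Bu4NF and AcOH at −78 °C then cleave the bridge with protonation at C5 to give 19.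

3. Step 11.
   - What may go wrong: the proton may be delivered to the bottom face, or re-enolisation on warming may return the more stable cis-fused ketone.
   - Fallback, from 17 back to 19: the hydrogen is delivered from a metal held by the C4 oxygen. Acid-catalysed dehydration (TsOH, toluene, 80 °C) gives the tetrasubstituted enone F6. Alkaline H2O2 epoxidises it opposite the C1 methyl to the epoxy ketone F7.
   - SmI2 in THF–MeOH at −90 °C then cleaves the C5–O bond. The samarium ion bridging the C4 alkoxide and the enolate oxygen carries the methanol that protonates C5, so the hydrogen arrives on the face of the C4 oxygen and 19 results.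

**Further compounds**
F1 | step 8 | β-hydroxy enone (11 without the triethylsilyl group) | C/C=C/C(=O)C[C@@](O)(C(C)C)CCC(C)(O)C(C)(Cl)Cl
F2 | step 8 | di-tert-butylsilylene-bridged (4H-1,3,2-dioxasiline) dienol ether with C1 dichloro carbinol | C/C=C/C1=C[C@@](C(C)C)(CCC(C)(O)C(C)(Cl)Cl)O[Si](C(C)(C)C)(C(C)(C)C)O1
F3 | step 8 | silylene-bridged dienol ether with tertiary α-chloro ketone | C/C=C/C1=C[C@@](C(C)C)(CCC(C)(Cl)C(C)=O)O[Si](C(C)(C)C)(C(C)(C)C)O1
F4 | step 8 | silylene-bridged cis-fused cycloadduct | C[C@H]1CC(=O)[C@@]2(C)CC[C@]3(C(C)C)[C@H]2C(=C1)O[Si](C(C)(C)C)(C(C)(C)C)O3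
F5 | step 10 | dioxasiline C5=C6 enol ether of 17 | C[C@H]1CC(=O)[C@@]2(C)CC[C@]3(C(C)C)C2=C(C1)O[Si](C(C)(C)C)(C(C)(C)C)O3
F6 | step 11 | C4=C5 en-6-one, C10 ketone | C[C@H]1CC(=O)[C@@]2(C)CCC(C(C)C)=C2C(=O)C1
F7 | step 11 | 4,5-epoxy-6,10-dione (oxygen on the top face) | C[C@H]1CC(=O)[C@@]2(C)CC[C@@]3(C(C)C)O[C@@]23C(=O)C1
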